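The chair opened the meeting by putting the flasks and the questions on the board.

| flask | starting material | protic impurity | remark | time |
|---|---|---|---|---|
| south | 0.084 M | 0.042 M | run made earlier |  |
| north-east | 0.084 M | 0.021 M | run made earlier |  |
| north-west | 0.084 M | 0.032 M | run made earlier |  |
| south-west | 0.17 M | 0.042 M | run made earlier |  |
| Tuesday's | 0.084 M | 0.0420 M | a closed flask charged with all of it at once and left for 20 min | 20 min |
| Sunday's | 0.084 M (fed, over 10.0 min) | 0.0420 M | a stirred flask in which starting material is dosed at a steady rate over 10.0 min without added volume, worked up at 20 min | 20 min |
| Friday's | 0.084 M | 0.0420 M | one stirred flow tank at steady state, fed with the mixture as stated, mean residence time 20 min |  |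
| Wednesday's | 0.084 M | 0.0420 M | one stirred flow tank at steady state, fed with the mixture as stated, mean residence time 100 min |  |

- south (time / min: target / %, starting material / %): 1.00: 0, 75; 2.00: 0, 56; 5.00: 0, 23; 12.0: 9, 1
- north-east (time / min: target / %, starting material / %): 3.00: 0, 42; 8.00: 3, 15; 15.0: 15, 2; 25.0: 32, 1
- north-west (time / min: target / %, starting material / %): 3.00: 0, 47; 8.00: 6, 12; 15.0: 14, 3; 25.0: 28, 0
- south-west (time / min: target / %, starting material / %): 3.00: 0, 45; 8.00: 5, 10; 15.0: 13, 0; 25.0: 34, 1

(readings scatter by 1.5 percentage points)

- the stated concentrations are those of everything mixed, before any reaction; amounts are the same in each set-up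
- the numbers in the tables scatter with a standard deviation of 1.5 percentage points
- the feed brings no volume worth counting
- the earlier runs were made in a closed, stirred flask

- the set-up with the highest amount of target at the outlet or at the end, in percent of the starting material put in ("none" if the first two lie within 2 percentage points) (Tuesday's / Sunday's / Friday's / Wednesday's / none)
- amount of target at the outlet or at the end, in percent of the starting material put in, Tuesday's
- amount of target at the outlet or at the end, in percent of the starting material put in, Sunday's
- amount of target at the outlet or at the end, in percent of the starting material put in, Friday's
- amount of target at the outlet or at the end, in percent of the starting material put in, Wednesday's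

The analyst pointed out that in the north-east run starting material reads 2% at 15.0 min, yet target climbs by 17 percentage points over the next 10.0 min. Across the north-east, north-west and south-west runs, the analyst said, that same interval gains on average 0.0173 min⁻¹ of the charge.

That was a first answer, which treats the whole charge as still waiting. The analyst then went round once more and put back the mean target reading of 22.7%. This gave the slow clock, the fraction of the charge not yet target that becomes target per minute late in a closed run: 0.0224 min⁻¹, or a time of 44.6 min.

The chair asked where the clock could be used. The analyst answered that 20 min is about half of that time, so the lag in the tables still weighs on the 20 min set-ups, and gave no number for them. Wednesday's 100 min is twice that time, so a stirred tank should pass on 2.24 parts in 3.24, a share of 69.1%, less whatever the impurity takes.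

The forecaster disagreed on that loss, holding that “The impurity therefore costs 50% of the charge here, leaving a 50% ceiling”. The forecast named Wednesday's as best, with 16% for Tuesday's, 10% for Sunday's, 12% for Friday's and 34% for Wednesday's, the last lower than the analyst's share.

The flasks gave 21.3% for Tuesday's, 13.3% for Sunday's, 20.4% for Friday's and 59.5% for Wednesday's, so Wednesday's is best.

    starting material ⇌ intermediate A (K = 1.01, k = 0.00464 s⁻¹)
    intermediate A → intermediate B (k = 7.45 × 10⁻⁴ s⁻¹)
    intermediate B → target (k = 0.00163 s⁻¹)
    intermediate A → intermediate C (k = 0.0364 s⁻¹)
    intermediate B ⇌ intermediate C (K = 0.512, k = 3.39 × 10⁻⁴ s⁻¹)
    starting material + protic impurity → quenched substrate (k = 0.0171 M⁻¹ s⁻¹)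

Wednesday's tank stands at 0.861 of the 69.1% reckoned from the clock. For 200 min the clock gives 98.9%, and Sunday's flask, left that long, gives 86.6%, which is 0.876 of it. Both target amounts lie above 50 per cent. On Tuesday's charge, the forward step from starting material to intermediate A alone has a half-life of 2.5 min, shorter than the 16 min of the step from starting material and protic impurity to quenched substrate alone. Those two half-lives differ by a factor of 6.40.

(The runs are calculated for an exercise; scatter was added.)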